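The pitfall is to read a vanished J as J.Z made, because J leaves by two routes: with Q into Z, and with Z into J.Z.

| setting | south-east | north-east | east | south |
|---|---|---|---|---|
| J | 0.050 M | 0.050 M | 0.050 M (fed, over 6.0 h) | 0.050 M |
| Q | 0.0450 M (in portions, 3, over 6.0 h) | 0.0450 M | 0.0450 M | 0.0450 M (fed, over 6.0 h) |
| X | 0.0600 M | 0.0600 M | 0.0600 M | 0.0600 M |
| time | 8.0 h | 8.0 h | 8.0 h | 8.0 h |
| remark | first portion at the start, last at 6.0 h | everything together at the start | all else is in the flask from the start; the feed brings no volume worth counting | all else is in the flask from the start; the feed brings no volume worth counting |

    J + Q ⇌ Z + D (K1 = 3.8, k1 = 77 M⁻¹ min⁻¹)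
    J + D ⇌ J.D, settled at all times (K2 = 4.8 M⁻¹)
    X + D → X.D (k3 = 32 M⁻¹ min⁻¹)
    J + Z → J.Z (k4 = 0.12 M⁻¹ min⁻¹)

- which flask leads in amount of J.Z, in percent of the J charged ("all alike" within 1.5 percentage points) (south-east / north-east / east / south / all alike)
- how much J.Z is there at the end, in percent of the J charged: south-east
- how much J.Z is there at the end, in percent of the J charged: north-east
- how much J.Z is there at the end, in percent of the J charged: east
- how much J.Z is there at the end, in percent of the J charged: south

- in percentages every species weighs as the J in it: one J.Z counts as two
- for D the J.D is counted in
- run time (south-east): 8.0 h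

We count half-lives, fastest first. The balance of J and D with J.D counts as instant, and at the start of north-east J.D stands at 0.24 of free D. Next, Q against J at its charge has a half-life of 0.180 min, and D against X one of 0.361 min. X at its charge takes D at 1.92 min⁻¹, faster than Z at 0.0450 M takes it back, at 0.912 min⁻¹. So in north-east, with J and X charged together with Q at the start, Q becomes Z within minutes.

The slow rung is the half-life of Z against J, ln 2 over the J + Z constant times the concentration of J. At the whole charge of J it is 1.93 h, far longer than the rungs above, and it stretches as J falls. With J in excess this is a pseudo-first-order count, and the same formula with Z in place of J gives the half-life of J.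

In north-east, 0.00500 M of J remains beside Z at 0.0450 M, so J has a half-life of 2.14 h. The run holds 3.74 of these, which gives 18.5%, since one J.Z counts as two.

In east, the last 0.00500 M of J arrives with about 2.30 h left, which gives 10.5%.

In south-east, the first portion leaves J at 0.0350 M. The gap holds 1.09 half-lives of Z, making 0.007957 M of J.Z. After the second portion, J at 0.0120 M is the lesser partner beside Z at 0.0220 M, and 0.687 half-lives of J make 0.004562 M. The 0.007438 M of J then left is less than the last portion of 0.0150 M, so that portion takes it. Our south-east count is 50.1%, the highest, and we leave south without a number.

The forecast, lower than our south-east count, names south-east with 47.5%, then 18.3% in north-east, 11.2% in east and 39.5% in south, on the ground that “J and Q convert almost stoichiometrically”.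

The flask gives 47.3% in south-east, 18.3% in north-east, 11.1% in east and 39.3% in south, so south-east leads.

In south-east at 2.97 h, Z has a half-life of 3.5 h against J's 12 h, so Z is turning over faster. That half-life is longer than the 2.75 h we held through the first gap, and our count stands above the result. In the neighbour of south-east with 0.20 M of J, each Q costs two J, so J ends near 0.110 M. The half-life of Z is then 0.875 h, and the last portion has 2.29 half-lives, leaving Z at 1.54% of the J charged. The computed flask has 1.45% of Z, with J.Z at 42.1%.

All constants belong to no real substance; the run is a simulation.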